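The pendant aryl ring is disconnected at C1'–C2'. That ring is unfolded into a 1,3,5-triketone chain whose first carbonyl (the future C1') is already bonded to C2 of the benzofuran. One base-mediated intramolecular aldol condensation of the terminal methyl carbon onto this ketone, with dehydration and enolisation, builds the whole resorcinol ring in a single operation. The precursor is a 1-(benzofuran-2-yl)hexane-1,3,5-trione carrying the finished 5-O-MOM, 6-OMe and 7-prenyl substituents. The step exploits the 1,3-relationship of the oxygens on C3' and C5' of the pendant ring, each meta to C1', the carbon joined to C2 of the furan ring.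

Key step: step 9

Remark: poly-β-carbonyl compounds are drawn in keto (or enolate) form although they will exist largely as enols; dienone 8, the only compound with a stereocentre, is transient and racemic.

Step 1
Reactants: 1 vanillin (4-hydroxy-3-methoxybenzaldehyde)
Product: 2 3-methoxy-4-(methoxymethoxy)benzaldehyde
Conditions: MOMCl, i-Pr2NEt, CH2Cl2, 0 °C → rt
Reagents that add atoms: chloromethyl methyl ether (MOMCl), COCCl
Why: Williamson-type O-alkylation of the acidic phenol with an α-chloro ether under amine base is routine and installs an acetal that survives every basic, oxidative and thermal step that follows.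

Step 2
Reactants: 2 3-methoxy-4-(methoxymethoxy)benzaldehyde
Product: 4 3-methoxy-4-(methoxymethoxy)phenol, via aryl formate 3 (not isolated)
Conditions: mCPBA, CH2Cl2, rt; then K2CO3 (cat.), MeOH, rt
Reagents that add atoms: meta-chloroperoxybenzoic acid (mCPBA), OOC(=O)c1cccc(Cl)c1
Why: Baeyer–Villiger oxidation in its Dakin-type variant, in which the electron-rich aryl group migrates to oxygen in preference to hydride and the aryl formate is then cleaved by mild base-catalysed methanolysis without touching the MOM acetal.

Step 3
Reactants: 4 3-methoxy-4-(methoxymethoxy)phenol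
Product: 5 2-hydroxy-4-methoxy-5-(methoxymethoxy)benzaldehyde
Conditions: MgCl2, Et3N, (CH2O)n, MeCN, reflux
Reagents that add atoms: paraformaldehyde (reacts as formaldehyde), C=O
Why: Magnesium-mediated ortho-formylation of a phenol (Casnati–Skattebøl reaction), in which the magnesium phenoxide directs formaldehyde to an ortho carbon and a second formaldehyde oxidises the benzylic alkoxide by hydride transfer; of the two ortho sites the open one para to OMe should be taken over the one wedged between OH and OMe.

Step 4
Reactants: 5 2-hydroxy-4-methoxy-5-(methoxymethoxy)benzaldehyde; 6 allyl bromide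
Product: 7 2-(allyloxy)-4-methoxy-5-(methoxymethoxy)benzaldehyde
Conditions: K2CO3, DMF, 50 °C
Reagents that add atoms: none
Why: Williamson ether synthesis with a reactive primary allylic bromide in a dipolar solvent, which readily alkylates even the hydrogen-bonded salicylaldehyde hydroxyl.

Step 5
Reactants: 7 2-(allyloxy)-4-methoxy-5-(methoxymethoxy)benzaldehyde
Product: 9 3-allyl-2-hydroxy-4-methoxy-5-(methoxymethoxy)benzaldehyde, via ortho-dienone 8 (not isolated)
Conditions: N,N-diethylaniline, 190 °C
Reagents that add atoms: none
Why: Aromatic Claisen rearrangement, a [3,3]-sigmatropic shift followed by tautomerisation of dienone 8, which can only end at C3 because the other ortho carbon carries the formyl group and the para carbon the MOM ether, so the three-carbon unit is placed regiospecifically between OH and OMe.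

Step 6
Reactants: 9 3-allyl-2-hydroxy-4-methoxy-5-(methoxymethoxy)benzaldehyde; 10 2-methylbut-2-ene
Product: 11 2-hydroxy-4-methoxy-5-(methoxymethoxy)-3-(3-methylbut-2-en-1-yl)benzaldehyde
Conditions: second-generation Grubbs catalyst (cat.), 10 (excess), CH2Cl2, 40 °C, sealed tube
Reagents that add atoms: none
Why: Olefin cross-metathesis of a terminal allyl group with excess 2-methylbut-2-ene, a standard allyl-to-prenyl conversion that tolerates free phenols and aldehydes and stops at the trisubstituted alkene, which is a poor metathesis substrate.

Step 7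
Reactants: 11 2-hydroxy-4-methoxy-5-(methoxymethoxy)-3-(3-methylbut-2-en-1-yl)benzaldehyde; 12 ethyl bromoacetate
Product: 14 ethyl 6-methoxy-5-(methoxymethoxy)-7-(3-methylbut-2-en-1-yl)-1-benzofuran-2-carboxylate, via aryloxyacetate 13 (not isolated)
Conditions: K2CO3, DMF, rt, then 110 °C
Reagents that add atoms: none
Why: Rap–Stoermer-type benzofuran annulation, in which phenoxide O-alkylation is followed on heating by intramolecular aldol addition of the ester α-carbon to the ortho formyl group and dehydration to the aromatic furan.

Step 8
Reactants: 14 ethyl 6-methoxy-5-(methoxymethoxy)-7-(3-methylbut-2-en-1-yl)-1-benzofuran-2-carboxylate; 15 acetylacetone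
Product: 17 1-[6-methoxy-5-(methoxymethoxy)-7-(3-methylbut-2-en-1-yl)-1-benzofuran-2-yl]hexane-1,3,5-trione, via dilithio acetylacetonate 16 (not isolated)
Conditions: 15 (excess), LiN(i-Pr)2 (2 equiv per 15), THF, 0 °C; then 14, −78 → 0 °C; AcOH quench
Reagents that add atoms: none
Why: Claisen-type C-acylation of a β-diketone dianion, whose more basic terminal carbanion attacks the non-enolisable heteroaryl ester with loss of ethoxide, the excess dianion taking up the acidic protons of the triketone so that it stays protected as its enolate until the mild acetic acid quench.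

Step 9
Reactants: 17 1-[6-methoxy-5-(methoxymethoxy)-7-(3-methylbut-2-en-1-yl)-1-benzofuran-2-yl]hexane-1,3,5-trione
Product: 19 5-[6-methoxy-5-(methoxymethoxy)-7-(3-methylbut-2-en-1-yl)-1-benzofuran-2-yl]benzene-1,3-diol, via aldol adduct 18 (not isolated)
Conditions: KOH (1 M, aq.), 1,4-dioxane, degassed, Ar, about 0.01 M, 25 → 60 °C; then AcOH to pH 6
Reagents that add atoms: none
Why: Hydroxide equilibrates triketone 17 with its enolates, and the small fraction enolised toward the terminal methyl carbon adds to the benzofuranyl ketone to give the symmetric 5-aryl-5-hydroxycyclohexane-1,3-dione 18, which loses water by E1cB elimination and tautomerises to the resorcinol, aromatisation making the sequence irreversible. The closest known reaction type is the polyketide-like intramolecular aldol condensation of 1,3,5-triketones to resorcinols, as in diacetylacetone to orcinol, and its variants with aryl ketone acceptors in 7-aryl-3,5,7-triketo acids. The carbocycle closes in the 6-(enolendo)-exo-trig mode, forming C1'–C2', and no other carbocycle is possible because only the terminal methyl lies five atoms from a carbonyl carbon. No stereocentre is formed. The selectivity needed is C–C closure over O-closure to the 2-aryl-6-methyl-4-pyrone, over bimolecular condensation and over retro-Claisen cleavage: aqueous alkali disfavours the pyrone and reopens it, high dilution under argon suppresses dimerisation and oxidation of the product, and the temperature is raised only as far as conversion requires. The donor-conjugated aryl ketone is a weaker acceptor than the methyl ketone of the parent case, so the risk of the route is concentrated here, while the MOM acetal and the prenyl group are inert to the medium.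

Step 10
Reactants: 19 5-[6-methoxy-5-(methoxymethoxy)-7-(3-methylbut-2-en-1-yl)-1-benzofuran-2-yl]benzene-1,3-diol
Product: 20 3-methoxy-5-[6-methoxy-5-(methoxymethoxy)-7-(3-methylbut-2-en-1-yl)-1-benzofuran-2-yl]phenol
Conditions: MeI (1 equiv), K2CO3 (1 equiv), acetone, rt
Reagents that add atoms: iodomethane (MeI), CI
Why: Williamson O-methylation limited to one equivalent of MeI; since the two phenols are homotopic only one mono-ether can form, and it should be separable by chromatography from the unreacted diol, which is recycled, and from the dimethyl ether, while the MOM group keeps the third phenol out of play.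

Step 11
Reactants: 20 3-methoxy-5-[6-methoxy-5-(methoxymethoxy)-7-(3-methylbut-2-en-1-yl)-1-benzofuran-2-yl]phenol
Product: 21 dinklagein A, 2-(3-hydroxy-5-methoxyphenyl)-6-methoxy-7-(3-methylbut-2-en-1-yl)-1-benzofuran-5-ol
Conditions: HCl (cat.), MeOH, 40 °C
Reagents that add atoms: none
Why: Acid-catalysed acetal exchange (MOM ether cleavage) in methanol, mild enough to spare the prenyl alkene, which has no free ortho phenol and therefore cannot close to a chroman.

Compound list

1 | vanillin (4-hydroxy-3-methoxybenzaldehyde) | COc1cc(C=O)ccc1O | starting material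
2 | 3-methoxy-4-(methoxymethoxy)benzaldehyde | COCOc1ccc(C=O)cc1OC | intermediate
3 | 3-methoxy-4-(methoxymethoxy)phenyl formate | COCOc1ccc(OC=O)cc1OC | intermediate
4 | 3-methoxy-4-(methoxymethoxy)phenol | COCOc1ccc(O)cc1OC | intermediate
5 | 2-hydroxy-4-methoxy-5-(methoxymethoxy)benzaldehyde | COCOc1cc(C=O)c(O)cc1OC | intermediate
6 | allyl bromide (3-bromoprop-1-ene) | C=CCBr | starting material
7 | 2-(allyloxy)-4-methoxy-5-(methoxymethoxy)benzaldehyde | C=CCOc1cc(OC)c(OCOC)cc1C=O | intermediate
8 | 5-allyl-4-methoxy-3-(methoxymethoxy)-6-oxocyclohexa-1,3-diene-1-carbaldehyde (racemic ortho-dienone) | O=CC1=CC(OCOC)=C(OC)C(CC=C)C1=O | intermediate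
9 | 3-allyl-2-hydroxy-4-methoxy-5-(methoxymethoxy)benzaldehyde | C=CCc1c(O)c(C=O)cc(OCOC)c1OC | intermediate
10 | 2-methylbut-2-ene | CC=C(C)C | starting material
11 | 2-hydroxy-4-methoxy-5-(methoxymethoxy)-3-(3-methylbut-2-en-1-yl)benzaldehyde | COCOc1cc(C=O)c(O)c(CC=C(C)C)c1OC | intermediate
12 | ethyl bromoacetate | CCOC(=O)CBr | starting material
13 | ethyl 2-[2-formyl-5-methoxy-4-(methoxymethoxy)-6-(3-methylbut-2-en-1-yl)phenoxy]acetate | CCOC(=O)COc1c(C=O)cc(OCOC)c(OC)c1CC=C(C)C | intermediate
14 | ethyl 6-methoxy-5-(methoxymethoxy)-7-(3-methylbut-2-en-1-yl)-1-benzofuran-2-carboxylate | CCOC(=O)c1cc2cc(OCOC)c(OC)c(CC=C(C)C)c2o1 | intermediate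
15 | acetylacetone (pentane-2,4-dione) | CC(=O)CC(C)=O | starting material
16 | dilithium salt of the acetylacetone dianion (terminal carbon and C3 deprotonated) | [Li+].[Li+].C=C([O-])C=C(C)[O-] | intermediate
17 | 1-[6-methoxy-5-(methoxymethoxy)-7-(3-methylbut-2-en-1-yl)-1-benzofuran-2-yl]hexane-1,3,5-trione | CC(=O)CC(=O)CC(=O)c1cc2cc(OCOC)c(OC)c(CC=C(C)C)c2o1 | intermediate
18 | 5-hydroxy-5-[6-methoxy-5-(methoxymethoxy)-7-(3-methylbut-2-en-1-yl)-1-benzofuran-2-yl]cyclohexane-1,3-dione | COCOc1cc2cc(C3(O)CC(=O)CC(=O)C3)oc2c(CC=C(C)C)c1OC | intermediate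
19 | 5-[6-methoxy-5-(methoxymethoxy)-7-(3-methylbut-2-en-1-yl)-1-benzofuran-2-yl]benzene-1,3-diol | COCOc1cc2cc(-c3cc(O)cc(O)c3)oc2c(CC=C(C)C)c1OC | intermediate
20 | 3-methoxy-5-[6-methoxy-5-(methoxymethoxy)-7-(3-methylbut-2-en-1-yl)-1-benzofuran-2-yl]phenol | COCOc1cc2cc(-c3cc(O)cc(OC)c3)oc2c(CC=C(C)C)c1OC | intermediate
21 | dinklagein A, 2-(3-hydroxy-5-methoxyphenyl)-6-methoxy-7-(3-methylbut-2-en-1-yl)-1-benzofuran-5-ol | COc1cc(O)cc(-c2cc3cc(O)c(OC)c(CC=C(C)C)c3o2)c1 | target

Total step count: 11. Longest linear sequence: 11 steps (1 to 21).

Steps most likely to fail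

Step 9. Enolisation toward the unactivated terminal methyl is rare and the donor-conjugated benzofuranyl ketone is a sluggish acceptor. Bimolecular condensation at the methyl ketone, retro-Claisen cleavage by hydroxide or closure through oxygen may therefore outrun the carbocyclisation. The fallback activates the nucleophilic terminus as a malonyl-type carbon and removes the extra carbon afterwards. It sets out from 17: the trianion (LiN(i-Pr)2, 3.3 equiv, THF, 0 °C) is carboxylated at the terminal carbon with CO2 to give 7-[6-methoxy-5-(methoxymethoxy)-7-(3-methylbut-2-en-1-yl)-1-benzofuran-2-yl]-3,5,7-trioxoheptanoic acid F1. In aqueous KOH at rt the doubly activated C2 methylene of this acid should add to the same aryl ketone and, after dehydration, give 2,4-dihydroxy-6-[6-methoxy-5-(methoxymethoxy)-7-(3-methylbut-2-en-1-yl)-1-benzofuran-2-yl]benzoic acid F2. Brief heating of this β-resorcylic acid in degassed DMSO at about 120 °C should decarboxylate it, and the route is rejoined at 19.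

Step 8. Proton transfer from the acidic triketone to the dianion, O-acylation, or slow addition to the donor-substituted ester may leave the acylation incomplete or give mixtures. The fallback builds the chain in two stages with the polarity reversed, so that the valuable fragment is the dianion and a simple acetyl donor is the electrophile. It sets out from 14: crossed Claisen condensation with the lithium enolate of acetone (LiN(SiMe3)2, acetone, THF, −78 → 0 °C) should give 1-[6-methoxy-5-(methoxymethoxy)-7-(3-methylbut-2-en-1-yl)-1-benzofuran-2-yl]butane-1,3-dione F3. Its dianion (LiN(i-Pr)2, 2.2 equiv, THF, 0 °C) is then acetylated at the terminal methyl with N-methoxy-N-methylacetamide, whose stable tetrahedral adduct prevents over-addition, and the route is rejoined at 17.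

Step 10. The second methylation competes with the first, and diol, mono-ether and di-ether may be hard to separate, so that material is lost in a late step. The fallback brings in the pendant ring already differentiated and forms the furan ring by palladium catalysis. It sets out from 11: Seyferth–Gilbert homologation with the Ohira–Bestmann reagent (dimethyl (1-diazo-2-oxopropyl)phosphonate, K2CO3, MeOH, rt) should give 2-ethynyl-5-methoxy-4-(methoxymethoxy)-6-(3-methylbut-2-en-1-yl)phenol F4. Sonogashira coupling with 3-iodo-5-methoxyphenol (Pd(PPh3)2Cl2, CuI, Et3N, DMF, 60 °C) should give 3-{[2-hydroxy-4-methoxy-5-(methoxymethoxy)-3-(3-methylbut-2-en-1-yl)phenyl]ethynyl}-5-methoxyphenol F5. This should cyclise in the same pot by 5-endo-dig attack of the phenol on the alkyne, and the route is rejoined at 20.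

Further compounds

F1 | step 9 | 7-[6-methoxy-5-(methoxymethoxy)-7-(3-methylbut-2-en-1-yl)-1-benzofuran-2-yl]-3,5,7-trioxoheptanoic acid | OC(=O)CC(=O)CC(=O)CC(=O)c1cc2cc(OCOC)c(OC)c(CC=C(C)C)c2o1
F2 | step 9 | 2,4-dihydroxy-6-[6-methoxy-5-(methoxymethoxy)-7-(3-methylbut-2-en-1-yl)-1-benzofuran-2-yl]benzoic acid | OC(=O)c1c(O)cc(O)cc1-c1cc2cc(OCOC)c(OC)c(CC=C(C)C)c2o1
F3 | step 8 | 1-[6-methoxy-5-(methoxymethoxy)-7-(3-methylbut-2-en-1-yl)-1-benzofuran-2-yl]butane-1,3-dione | CC(=O)CC(=O)c1cc2cc(OCOC)c(OC)c(CC=C(C)C)c2o1
F4 | step 10 | 2-ethynyl-5-methoxy-4-(methoxymethoxy)-6-(3-methylbut-2-en-1-yl)phenol | C#Cc1cc(OCOC)c(OC)c(CC=C(C)C)c1O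
F5 | step 10 | 3-{[2-hydroxy-4-methoxy-5-(methoxymethoxy)-3-(3-methylbut-2-en-1-yl)phenyl]ethynyl}-5-methoxyphenol | COc1cc(O)cc(C#Cc2cc(OCOC)c(OC)c(CC=C(C)C)c2O)c1
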